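## Retrosynthetic overview

1. The target comes from its tris-MOM ether by acid cleavage, and that flavanone from the flavan-4-ol by oxidation of the C4 carbinol.
2. Ring C is closed last through the O1–C8a aryl ether bond. An acyclic (S)-1,3-diol with a 2-fluoroaryl ring A is converted into the C8–C8a aryne, the C2 alkoxide adds to C8a, and the carbanion left at C8 takes the prenyl group in the same flask. The enabling feature is that O1-bearing C8a and prenyl-bearing C8 are neighbouring ring-A carbons, with the C7 oxygen beside C8 and with C8a tied to the C2 oxygen through C4a–C4–C3 (six-membered ring C).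
3. The diol comes from a 1,3-diketone: transfer hydrogenation with RuCl(p-cymene)[(S,S)-TsDPEN] sets C2, and NaBH4 brings C4 to the alcohol level, which masks the ketone during the organolithium step. The diketone comes from a Claisen condensation of a ring-A methyl ketone with a ring-B ester.
4. The ring-B ester comes from a γ-selective allyl–aryl coupling (1,1-dimethylallyl group) followed by MOM-directed ortho-lithiation and carboxylation. The ring-A ketone comes from Houben–Hoesch acylation of 5-fluororesorcinol followed by MOM protection.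
5. Order of ring formation: rings A and B are bought as benzene rings; ring C is the only ring made, in step 8.

Key step: step 8

Remark: C4 is carried as a mixture of epimers from step 7 to step 9, where it becomes the ketone, so the SMILES of 14 and 16–19 leave that centre open; compounds 1, 2, 6 and 15 are taken as commercially available.

## Route

Step 1
Reactants: 1 1-bromo-4-(methoxymethoxy)benzene; 2 4,4,5,5-tetramethyl-2-(3-methylbut-2-en-1-yl)-1,3,2-dioxaborolane
Product: 3 1-(methoxymethoxy)-4-(2-methylbut-3-en-2-yl)benzene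
Conditions: Pd(OAc)2 (2 mol%), bulky dialkylbiarylphosphine chosen for γ-selectivity (4 mol%), aq K3PO4, THF, 40 °C
Reagents that add atoms: none
Why: Suzuki–Miyaura coupling of an allylboronate in its γ-selective mode, in which SE2′-type transmetalation places palladium on the tertiary carbon and the bulky ligand should make reductive elimination faster than σ–π–σ isomerisation, so that the aryl group ends up on the quaternary carbon; no stereocentre is formed.

Step 2
Reactants: 3 1-(methoxymethoxy)-4-(2-methylbut-3-en-2-yl)benzene
Product: 5 methyl 2-(methoxymethoxy)-5-(2-methylbut-3-en-2-yl)benzoate, via aryllithium 4 (not isolated)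
Conditions: n-BuLi, TMEDA, THF, −78 → 0 °C; then inverse addition to ClCO2Me (3 equiv), THF, −78 °C
Reagents that add atoms: methyl chloroformate, COC(=O)Cl
Why: Directed ortho-metalation, in which the MOM ether directs lithiation to one of its two equivalent ortho positions (the side chain has no benzylic or allylic hydrogen) and inverse addition to excess chloroformate should give the ester without double addition.

Step 3
Reactants: 6 5-fluorobenzene-1,3-diol
Product: 8 1-(2-fluoro-4,6-dihydroxyphenyl)ethan-1-one, via ketiminium chloride 7 (not isolated)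
Conditions: MeCN, ZnCl2 (cat.), HCl (g), Et2O, 0 °C; then H2O, 100 °C
Reagents that add atoms: acetonitrile, CC#N; water, O
Why: Houben–Hoesch acylation, in which the nitrilium electrophile should attack one of the two equivalent positions between a hydroxyl and fluorine (para to the other hydroxyl) rather than the position between the two hydroxyls, and the ketiminium salt is hydrolysed to the ketone.

Step 4
Reactants: 8 1-(2-fluoro-4,6-dihydroxyphenyl)ethan-1-one
Product: 10 1-[2-fluoro-4,6-bis(methoxymethoxy)phenyl]ethan-1-one, via disodium bisphenoxide 9 (not isolated)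
Conditions: NaH (2.4 equiv), DMF, 0 °C; then MOMCl (2.4 equiv), 0 °C → rt
Reagents that add atoms: chloromethyl methyl ether (MOMCl), COCCl
Why: Williamson-type O-alkylation of both phenoxides, the strong base being needed to break the hydrogen bond of the hydroxyl next to the acetyl group.

Step 5
Reactants: 10 1-[2-fluoro-4,6-bis(methoxymethoxy)phenyl]ethan-1-one; 5 methyl 2-(methoxymethoxy)-5-(2-methylbut-3-en-2-yl)benzoate
Product: 12 1-[2-fluoro-4,6-bis(methoxymethoxy)phenyl]-3-[2-(methoxymethoxy)-5-(2-methylbut-3-en-2-yl)phenyl]propane-1,3-dione, via lithium enolate 11 (not isolated)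
Conditions: LiN(SiMe3)2 (2.5 equiv), THF, −78 °C; then 5, −78 °C → rt; AcOH quench
Reagents that add atoms: none
Why: Crossed Claisen condensation, in which the lithium enolate of the hindered ketone acylates at carbon with the non-enolisable aryl ester and formation of the diketonate drives the reaction, while the lithium counter-ion and low temperature should keep the diketonate from displacing the ortho fluoride.

Step 6
Reactants: 12 1-[2-fluoro-4,6-bis(methoxymethoxy)phenyl]-3-[2-(methoxymethoxy)-5-(2-methylbut-3-en-2-yl)phenyl]propane-1,3-dione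
Product: 13 (3S)-1-[2-fluoro-4,6-bis(methoxymethoxy)phenyl]-3-hydroxy-3-[2-(methoxymethoxy)-5-(2-methylbut-3-en-2-yl)phenyl]propan-1-one
Conditions: RuCl(p-cymene)[(S,S)-TsDPEN] (2 mol%), HCO2H/Et3N (5:2), CH2Cl2, 30 °C
Reagents that add atoms: none
Why: Noyori–Ikariya asymmetric transfer hydrogenation, in which the ring-B carbonyl should be reduced first because the ring-A carbonyl is shielded by fluorine and a MOM ether, and the (S,S) ligand is expected, by analogy with acetophenone and 1,3-diaryl-1,3-diketones, to give the (S)-carbinol that becomes C2 (to be confirmed on the product, with the (R,R) ligand used if the sense proves opposite); any diol from over-reduction is the product of step 7 and is carried along.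

Step 7
Reactants: 13 (3S)-1-[2-fluoro-4,6-bis(methoxymethoxy)phenyl]-3-hydroxy-3-[2-(methoxymethoxy)-5-(2-methylbut-3-en-2-yl)phenyl]propan-1-one
Product: 14 (1S,3RS)-3-[2-fluoro-4,6-bis(methoxymethoxy)phenyl]-1-[2-(methoxymethoxy)-5-(2-methylbut-3-en-2-yl)phenyl]propane-1,3-diol
Conditions: NaBH4, MeOH/THF, 0 °C → rt
Reagents that add atoms: none
Why: Hydride reduction of the remaining aryl ketone, where the new C4 carbinol needs no control because it is oxidised again in step 9 and the basic medium avoids ionisation of the electron-rich benzylic alcohol.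

Step 8
Reactants: 14 (1S,3RS)-3-[2-fluoro-4,6-bis(methoxymethoxy)phenyl]-1-[2-(methoxymethoxy)-5-(2-methylbut-3-en-2-yl)phenyl]propane-1,3-diol; 15 1-bromo-3-methylbut-2-ene
Product: 19 (2S,4RS)-5,7-bis(methoxymethoxy)-2-[2-(methoxymethoxy)-5-(2-methylbut-3-en-2-yl)phenyl]-8-(3-methylbut-2-en-1-yl)-3,4-dihydro-2H-chromen-4-ol, via ortho-fluoroaryllithium dialkoxide 16 (not isolated), via aryne dialkoxide 17 (not isolated), via C8 aryllithium 18 (not isolated)
Conditions: LiTMP (lithium 2,2,6,6-tetramethylpiperidide, 3.2 equiv, stock solution), THF (0.02 M), −78 °C, then −78 → −10 °C; re-cool, CuBr·SMe2 (20 mol%), 15 (1.3 equiv), −78 → 0 °C; H2O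
Reagents that add atoms: none
Why: Proposed new method: LiTMP turns both hydroxyls into lithium alkoxides and then removes C8–H, the ring-A proton flanked by the C8a fluorine and the C7 MOM ether (16); on warming, 16 loses LiF to give the C8–C8a aryne 17, the tethered C2 alkoxide adds to C8a (6-exo-dig closure of ring C through the O1–C8a bond), and the aryllithium 18 left at C8 is prenylated at the primary carbon of 15 under CuBr catalysis. The closest known reaction types are the ring closure of (haloaryl)alkanols to chromans through arynes and the three-component couplings of 3-alkoxyarynes made from 2-fluoro-6-alkoxyphenyllithiums, in which a nucleophile adds meta to the alkoxy group and the aryl-metal left ortho to it is captured by an electrophile; what is new is a tethered, unprotected alkoxide as the nucleophile combined with an allylic halide as the terminating electrophile on a polyanion. Both the tether (attack at C8 would need a meta-bridged ring) and the inductive effect of the C7 oxygen, which favours negative charge at C8, put oxygen on C8a and carbon on C8. No stereocentre is formed: C2 enters as the (S)-alkoxide and its C–O bond is never broken, so its configuration is retained, and the two C4 epimers should behave alike. The step needs lithiation at C8 rather than C6 (fluorine is the stronger acidifying group, LiTMP metalation can equilibrate, and only the C8 anion is drained by loss of LiF), ring closure rather than intermolecular capture of the aryne (high dilution, hindered amine), and C- rather than O-prenylation with α rather than γ attack (the lithium alkoxide is inert to the bromide at or below 0 °C and the γ carbon is fully substituted).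

Step 9
Reactants: 19 (2S,4RS)-5,7-bis(methoxymethoxy)-2-[2-(methoxymethoxy)-5-(2-methylbut-3-en-2-yl)phenyl]-8-(3-methylbut-2-en-1-yl)-3,4-dihydro-2H-chromen-4-ol
Product: 20 (2S)-5,7-bis(methoxymethoxy)-2-[2-(methoxymethoxy)-5-(2-methylbut-3-en-2-yl)phenyl]-8-(3-methylbut-2-en-1-yl)-2,3-dihydro-4H-chromen-4-one
Conditions: n-Pr4N[RuO4] (5 mol%), NMO, 4 Å MS, CH2Cl2, rt
Reagents that add atoms: none
Why: Ley–Griffith oxidation of the benzylic secondary alcohol under neutral conditions, which should leave both alkenes, the MOM ethers and C2 untouched (no base to open the ring by β-elimination) and converges both C4 epimers.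

Step 10
Reactants: 20 (2S)-5,7-bis(methoxymethoxy)-2-[2-(methoxymethoxy)-5-(2-methylbut-3-en-2-yl)phenyl]-8-(3-methylbut-2-en-1-yl)-2,3-dihydro-4H-chromen-4-one
Product: 21 (2S)-5,7-dihydroxy-2-[2-hydroxy-5-(2-methylbut-3-en-2-yl)phenyl]-8-(3-methylbut-2-en-1-yl)-2,3-dihydro-4H-chromen-4-one (CID51040684)
Conditions: 3 M aq HCl, MeOH, 40 °C
Reagents that add atoms: none
Why: Acid-catalysed acetal exchange removes the three MOM groups under conditions mild enough that cyclisation of the prenyl group onto the C7 hydroxyl and acid-induced opening of ring C at C2 should not compete.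

## Compound list

1 | 1-bromo-4-(methoxymethoxy)benzene | COCOc1ccc(Br)cc1 | starting material
2 | 4,4,5,5-tetramethyl-2-(3-methylbut-2-en-1-yl)-1,3,2-dioxaborolane | CC(C)=CCB1OC(C)(C)C(C)(C)O1 | starting material
3 | 1-(methoxymethoxy)-4-(2-methylbut-3-en-2-yl)benzene | C=CC(C)(C)c1ccc(OCOC)cc1 | intermediate
4 | [2-(methoxymethoxy)-5-(2-methylbut-3-en-2-yl)phenyl]lithium | [Li]c1cc(C(C)(C)C=C)ccc1OCOC | intermediate
5 | methyl 2-(methoxymethoxy)-5-(2-methylbut-3-en-2-yl)benzoate | C=CC(C)(C)c1ccc(OCOC)c(C(=O)OC)c1 | intermediate
6 | 5-fluorobenzene-1,3-diol | Oc1cc(O)cc(F)c1 | starting material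
7 | 1-(2-fluoro-4,6-dihydroxyphenyl)ethan-1-iminium chloride | CC(=[NH2+])c1c(O)cc(O)cc1F.[Cl-] | intermediate
8 | 1-(2-fluoro-4,6-dihydroxyphenyl)ethan-1-one | CC(=O)c1c(O)cc(O)cc1F | intermediate
9 | disodium 4-acetyl-5-fluorobenzene-1,3-diolate | CC(=O)c1c([O-])cc([O-])cc1F.[Na+].[Na+] | intermediate
10 | 1-[2-fluoro-4,6-bis(methoxymethoxy)phenyl]ethan-1-one | CC(=O)c1c(OCOC)cc(OCOC)cc1F | intermediate
11 | lithium 1-[2-fluoro-4,6-bis(methoxymethoxy)phenyl]ethen-1-olate | [Li]OC(=C)c1c(OCOC)cc(OCOC)cc1F | intermediate
12 | 1-[2-fluoro-4,6-bis(methoxymethoxy)phenyl]-3-[2-(methoxymethoxy)-5-(2-methylbut-3-en-2-yl)phenyl]propane-1,3-dione | C=CC(C)(C)c1ccc(OCOC)c(C(=O)CC(=O)c2c(OCOC)cc(OCOC)cc2F)c1 | intermediate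
13 | (3S)-1-[2-fluoro-4,6-bis(methoxymethoxy)phenyl]-3-hydroxy-3-[2-(methoxymethoxy)-5-(2-methylbut-3-en-2-yl)phenyl]propan-1-one | C=CC(C)(C)c1ccc(OCOC)c([C@@H](O)CC(=O)c2c(OCOC)cc(OCOC)cc2F)c1 | intermediate
14 | (1S,3RS)-3-[2-fluoro-4,6-bis(methoxymethoxy)phenyl]-1-[2-(methoxymethoxy)-5-(2-methylbut-3-en-2-yl)phenyl]propane-1,3-diol | C=CC(C)(C)c1ccc(OCOC)c([C@@H](O)CC(O)c2c(OCOC)cc(OCOC)cc2F)c1 | intermediate
15 | 1-bromo-3-methylbut-2-ene | CC(C)=CCBr | starting material
16 | trilithio derivative of 14 (both alkoxides, C8 lithiated, fluorine in place) | C=CC(C)(C)c1ccc(OCOC)c([C@@H](O[Li])CC(O[Li])c2c(OCOC)cc(OCOC)c([Li])c2F)c1 | intermediate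
17 | C8–C8a aryne, dilithium dialkoxide | C=CC(C)(C)c1ccc(OCOC)c([C@@H](O[Li])CC(O[Li])C2=C(OCOC)C=C(OCOC)C#C2)c1 | intermediate
18 | (2S)-8-lithio-flavan-4-olate, lithium salt (ring C closed) | C=CC(C)(C)c1ccc(OCOC)c([C@@H]2CC(O[Li])c3c(OCOC)cc(OCOC)c([Li])c3O2)c1 | intermediate
19 | (2S,4RS)-5,7-bis(methoxymethoxy)-2-[2-(methoxymethoxy)-5-(2-methylbut-3-en-2-yl)phenyl]-8-(3-methylbut-2-en-1-yl)-3,4-dihydro-2H-chromen-4-ol | C=CC(C)(C)c1ccc(OCOC)c([C@@H]2CC(O)c3c(OCOC)cc(OCOC)c(CC=C(C)C)c3O2)c1 | intermediate
20 | (2S)-5,7-bis(methoxymethoxy)-2-[2-(methoxymethoxy)-5-(2-methylbut-3-en-2-yl)phenyl]-8-(3-methylbut-2-en-1-yl)-2,3-dihydro-4H-chromen-4-one | C=CC(C)(C)c1ccc(OCOC)c([C@@H]2CC(=O)c3c(OCOC)cc(OCOC)c(CC=C(C)C)c3O2)c1 | intermediate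
21 | (2S)-5,7-dihydroxy-2-[2-hydroxy-5-(2-methylbut-3-en-2-yl)phenyl]-8-(3-methylbut-2-en-1-yl)-2,3-dihydro-4H-chromen-4-one | C=CC(C)(C)c1ccc(O)c([C@@H]2CC(=O)c3c(O)cc(O)c(CC=C(C)C)c3O2)c1 | target

## Step count and risks

Total step count: 10. Longest linear sequence: 8 steps (steps 3–10 from 6, or steps 1, 2 and 5–10 from 1).

Steps most likely to fail:

1. Step 8. The cascade may fail through competing metalation at C6, intermolecular capture of the aryne, or O-alkylation and γ-attack in the prenyl quench. The fallback sets out from 14 and comes back at 19; it keeps the O1–C8a closure but separates the two bond formations into known operations. Diol 14 is metalated with LiTMP at −78 °C as before, but the cold ortho-fluoroaryllithium is transmetalated with CuBr·SMe2 (1.1 equiv) and prenylated with 15 without warming, so that no fluoride is lost. This directed ortho-metalation with copper-mediated allylation should give (1S,3RS)-3-[2-fluoro-4,6-bis(methoxymethoxy)-3-(3-methylbut-2-en-1-yl)phenyl]-1-[2-(methoxymethoxy)-5-(2-methylbut-3-en-2-yl)phenyl]propane-1,3-diol F1. Ring C would then be closed by intramolecular nucleophilic aromatic substitution of the fluoride by the C2 alkoxide (KN(SiMe3)2, THF/DMPU, 60 °C), the known way from 3-(2-fluorophenyl)propan-1-ols to chromans. No aryne can form here because both positions next to fluorine are substituted, and the product is 19.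

2. Step 6. Hydride transfer to the enolised, ortho-substituted diketone may be slow or poorly face-selective, or the product may be over-reduced or dehydrated. The fallback sets out from 4 and 11 (that is, from 3 and 10) and comes back at 13, bypassing 12; C2 is set in the C2–C3 bond-forming event instead of a reduction. Aryllithium 4 is quenched with DMF to give 2-(methoxymethoxy)-5-(2-methylbut-3-en-2-yl)benzaldehyde F2. Enolate 11 is silylated with Me3SiCl to give {1-[2-fluoro-4,6-bis(methoxymethoxy)phenyl]ethenyl}oxy(trimethyl)silane F3. An enantioselective Mukaiyama aldol addition of F3 to F2 under a chiral boron Lewis acid (tryptophan-derived N-tosyl B-butyl oxazaborolidinone, 20 mol%, EtCN, −78 °C, enantiomer chosen to give the (S)-carbinol) should give the trimethylsilyl ether of 13, (3S)-1-[2-fluoro-4,6-bis(methoxymethoxy)phenyl]-3-[2-(methoxymethoxy)-5-(2-methylbut-3-en-2-yl)phenyl]-3-(trimethylsilyloxy)propan-1-one F4. Its Si–O bond is cleaved in the work-up (dilute HCl, THF, 0 °C) to give 13.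

3. Step 1. Allyl transfer may go through the α carbon after σ–π–σ isomerisation of the allylpalladium intermediate and give the linear prenyl arene. The fallback sets out from 1 and comes back at 3; the quaternary benzylic carbon is built by enolate arylation. Pd(dba)2/P(t-Bu)3-catalysed α-arylation of the lithium enolate of methyl isobutyrate (LiNCy2, toluene, rt) with 1 should give methyl 2-[4-(methoxymethoxy)phenyl]-2-methylpropanoate F5. Reduction with i-Bu2AlH (CH2Cl2, −78 °C) gives 2-[4-(methoxymethoxy)phenyl]-2-methylpropanal F6, and Wittig methylenation (Ph3P=CH2, THF) gives 3.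

## Further compounds

F1 | step 8 | (1S,3RS)-3-[2-fluoro-4,6-bis(methoxymethoxy)-3-(3-methylbut-2-en-1-yl)phenyl]-1-[2-(methoxymethoxy)-5-(2-methylbut-3-en-2-yl)phenyl]propane-1,3-diol | C=CC(C)(C)c1ccc(OCOC)c([C@@H](O)CC(O)c2c(OCOC)cc(OCOC)c(CC=C(C)C)c2F)c1
F2 | step 6 | 2-(methoxymethoxy)-5-(2-methylbut-3-en-2-yl)benzaldehyde | C=CC(C)(C)c1ccc(OCOC)c(C=O)c1
F3 | step 6 | {1-[2-fluoro-4,6-bis(methoxymethoxy)phenyl]ethenyl}oxy(trimethyl)silane | C=C(O[Si](C)(C)C)c1c(OCOC)cc(OCOC)cc1F
F4 | step 6 | (3S)-1-[2-fluoro-4,6-bis(methoxymethoxy)phenyl]-3-[2-(methoxymethoxy)-5-(2-methylbut-3-en-2-yl)phenyl]-3-(trimethylsilyloxy)propan-1-one | C=CC(C)(C)c1ccc(OCOC)c([C@@H](O[Si](C)(C)C)CC(=O)c2c(OCOC)cc(OCOC)cc2F)c1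
F5 | step 1 | methyl 2-[4-(methoxymethoxy)phenyl]-2-methylpropanoate | COC(=O)C(C)(C)c1ccc(OCOC)cc1
F6 | step 1 | 2-[4-(methoxymethoxy)phenyl]-2-methylpropanal | O=CC(C)(C)c1ccc(OCOC)cc1
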